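Core numbering of the target is used for every intermediate: C1 (methyl-bearing bridgehead), C2 (CH carrying the carbinol arm), C3 (quaternary), C4 (bridgehead CH), C5, C6 and O7.

## Analysis of the target

Target 34 is a C20 bromochloro ether built on a 7-oxabicyclo[2.2.1]heptane, that is, a cyclohexane ring C1–C6 whose C1 and C4 are linked by O7. C1 is a fully substituted bridgehead with a methyl group and C4 is a bridgehead CH. C2 carries the 3-hydroxy-3-methylpent-4-enyl arm on the endo face, and C3 is quaternary with an endo methyl group and an exo 3-bromo-4-chloro-4-methylpentyl arm. The four contiguous core centres are (1S,2S,3S,4R): the two arms are trans across C2–C3, and the oxygen bridge is anti to the C2 arm and to the C3 methyl group. The (S)-tertiary vinyl carbinol and the (S)-CHBr centre are too far from the core to be relayed from it and need reagent control. The tertiary allylic alcohol ionises under acid, the vicinal secondary bromide/tertiary chloride is lost to base, reducing metals and soft nucleophiles, and the tertiary bridging ether is open to strong Lewis acids. The difficulty lies in the fully substituted C1 and C3 flanking C2, and in two arms whose functional groups tolerate little of each other's chemistry. The strategy rests on O7 being a one-atom bridge that can only join C1 and C4 cis: if C1–O7 is made from a C1 cation and a C4 hydroxyl, C4 alone dictates C1, and any configuration C1 had in the monocycle is erased.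

## Retrosynthetic reasoning

**Halogens (34 back to 30).** The C–Br centre has no neighbour that could control it, so it is traced to the (R)-epoxide 31, opened at its secondary carbon with inversion to bromohydrin 32, and the tertiary hydroxyl is then exchanged for chlorine (33). The bromochloride is made last because it would not survive the zinc, hydride and ylide steps of the other arm. The exchange runs through a cation, which a free tertiary allylic alcohol would not survive, so that alcohol is carried as its silyl ether (30 to 33) and freed in the last step.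

**Vinyl carbinol (30 back to 26).** The tertiary C–O bond is kept and the vinyl group is traced to epoxy iodide 28 by a reductive 1,3-transposition, which in turn comes from epoxy alcohol 27. This puts the carbinol centre under the control of an asymmetric epoxidation of the E allylic alcohol 26. The reducing metal needed here is the reason this arm is finished before any halogen is introduced.

**Allylic alcohol (26 back to 21).** The trisubstituted olefin of 26 is cut between the vinylic carbon and the hydroxymethyl carbon and traced to terminal alkyne 24 by syn-carbometalation, which fixes the E geometry that the epoxidation turns into configuration. Alkyne 24 comes from aldehyde 23, alcohol 22 and pivalate 21.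

**Homoprenyl arm (21 back to 17).** The trisubstituted olefin is cut by an olefination of aldehyde 20, which comes from the allyl group of 17 via alcohol 19. Allyl is chosen for C3 because a quaternary centre needs a reactive electrophile, and a monosubstituted olefin is the least nucleophilic one to take through an acid step.

**Key disconnection (17 back to 15 and 16).** C1–O7 is the only ring bond of 17 that is not part of the carbocycle; cutting it gives a cyclohexane-1,4-diol with a tertiary carbinol at C1 and a secondary one at C4. In the forward sense C1 is ionised and the C4 hydroxyl closes the bridge, so both C1 epimers 15 and 16 give 17. The step needs C2, C3 and C4 already in place.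

**C1 carbinol (15/16 back to 13).** The C1 methyl and hydroxyl are disconnected together to ketone 14 and its ketal 13. A C1 stereocentre set early would have to pass through the C3 allylation and the C4 reduction, where the two C1 epimers would adopt different ring conformations and need not react alike. C1 is therefore kept as a symmetric ketal through those steps, and the methyl group is added last, where face selectivity is irrelevant because the key step removes it.

**C4 and C5–C6 (13 back to 11).** C4 decides the face of the bridge, so it is set by a catalyst-controlled reduction of ketone 12, not by the ring. Ketone 12 comes from enone 11 by conjugate reduction, which leaves the allyl group alone.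

**C3 and C2 (11 back to 1).** The quaternary centre is cut twice at C3: allyl bromide 9 on 8, and a methyl group on 6. The enone double bond and the fully substituted C1 leave C3 as the only enolisable position, and putting allyl in second places it anti to the C2 arm. Enone 6 is cut at the C2–arm bond to the symmetric dienone 4 and iodide 3 (from 1 via 2); an enantioselective conjugate addition desymmetrises 4 and sets C2.

## Alternatives that were turned down

**Alternative 1:** The disconnection cuts both arm-to-ring bonds at C2 and C3 of a monocyclic ketal ketone. In the forward key step CuBr·SMe2 with a chiral ferrocenyl diphosphine catalyses 1,4-addition of Grignard reagent A3 to enone A2, and the magnesium enolate is alkylated by iodide A4 to give A1; no ring is closed.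
- For: C2 and C3 are set in one flask and the homoprenyl chain arrives intact. This saves the three steps 17 to 21, and on step economy at this stage it is stronger than the chosen route.
- Against: A2 is an α-methyl enone whose β-carbon sits next to a spiro ketal, a poor acceptor for asymmetric Grignard addition. Making a quaternary centre from a hindered magnesium enolate and the unactivated iodide A4 is likely to be slow and to lose out to proton transfer. The oxygen bridge must still be made afterwards, and then a trisubstituted olefin 1,3 to C1 would face the cation.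
- Comparison: the chosen route pays three steps for the homologation, but builds C3 with allyl bromide and lets only a monosubstituted olefin meet acid.

**Alternative 2:** The disconnection is the C2–C3 bond, traced to a ring contraction of an oxabicyclo[3.2.1]octanone. Irradiation of diazo ketone A6 in an alcohol expels N2, C3 migrates to the carbene carbon, and the ketene is trapped as ester A5.
- For: the bridge and both bridgeheads exist before the key step, so no cation at C1 is ever needed. On that point it is stronger than the chosen route, whose main risk is that cation. Diazo transfer also has only one possible site.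
- Against: C2 is set by protonation of a ketene-derived enol, at a centre that stays epimerisable. The ester must be extended by four carbons at a carbon flanked by two fully substituted ones. The homoprenyl olefin lies within reach of the carbene. The quaternary C3 must be built enantioselectively into the bicyclic ketone beforehand, without an obvious catalytic handle.
- Comparison: the chosen route sets C2 by a catalyst and C3 by a cyclic enolate before any ring is closed, and reaches the bridged core in ten steps.

**Alternative 3:** The disconnection is the C1–C2 bond, with C1–O7 formed in the same flask. A silyl triflate turns hydroxy ketone A8, through its cyclic hemiketal, into an oxolanyl oxocarbenium ion, which the propargylsilane attacks through the alkyne carbon bound to C3 to give allene A7.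
- For: both rings and the tetrasubstituted C1 are formed in one step from a chain, a larger gain in complexity than the one bond and one ring of the chosen key step.
- Against: A8 needs a quaternary C3 next to the C4 carbinol made with acyclic stereocontrol. The allene must then be turned into a CH bearing a five-carbon arm, so C2 is set late by an addition of uncertain regio- and face-selectivity, beside a second olefin. The homoprenyl olefin is also a competent nucleophile towards the oxocarbenium ion.
- Comparison: the chosen route gains less per step at the key stage but leaves no stereocentre of the core to be set after ring closure.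

Key step: step 10

Assumption: in step 3 the ligand is taken to impose the same sense of attack on the enone face as it does with cyclohex-2-enone; if the opposite holds, the enantiomeric ligand is used.

## Route

Step 1
Reactants: 1 3-bromopropan-1-ol
Product: 2 3-bromopropyl 2,2-dimethylpropanoate
Conditions: t-BuCOCl, pyridine, CH2Cl2, 0 °C → rt
Reagents that add atoms: pivaloyl chloride, CC(C)(C)C(=O)Cl
Why: Acylation of a primary alcohol; the pivalate has no α-hydrogen and should resist the amide bases, organometallics and acid used up to step 13.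

Step 2
Reactants: 2 3-bromopropyl 2,2-dimethylpropanoate
Product: 3 3-iodopropyl 2,2-dimethylpropanoate
Conditions: NaI, acetone, reflux
Reagents that add atoms: sodium iodide, [Na+].[I-]
Why: Finkelstein exchange driven by precipitation of NaBr; the iodide is needed for the iodine–zinc exchange of step 3.

Step 3
Reactants: 3 3-iodopropyl 2,2-dimethylpropanoate; 4 4,4-dimethoxycyclohexa-2,5-dien-1-one
Product: 6 3-[(1S)-2,2-dimethoxy-5-oxocyclohex-3-en-1-yl]propyl 2,2-dimethylpropanoate, via bis[3-(pivaloyloxy)propyl]zinc 5 (not isolated)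
Conditions: 3, Et2Zn, CuI (cat.), 50 °C, then volatiles removed in vacuo; Cu(OTf)2 (2 mol%), (R)-binaphthyl-2,2′-diyl N,N-bis[(S)-1-phenylethyl]phosphoramidite (4 mol%), PhMe, −30 °C, then 4; aq. NH4Cl
Reagents that add atoms: diethylzinc, CC[Zn]CC (supplies the zinc of 5 only)
Why: Iodine–zinc exchange gives the ester-bearing dialkylzinc, and copper–phosphoramidite-catalysed enantioselective 1,4-addition of dialkylzincs to 4,4-disubstituted cyclohexadienones is a known desymmetrisation. The ligand selects one enantiotopic enone face and so sets C2 as (S), while the zinc enolate formed guards against a second addition.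

Step 4
Reactants: 6 3-[(1S)-2,2-dimethoxy-5-oxocyclohex-3-en-1-yl]propyl 2,2-dimethylpropanoate
Product: 8 3-[(1S,6S)-2,2-dimethoxy-6-methyl-5-oxocyclohex-3-en-1-yl]propyl 2,2-dimethylpropanoate, via lithium dienolate 7 (not isolated)
Conditions: LiN(i-Pr)2, THF, −78 °C; MeI, −78 → −30 °C
Reagents that add atoms: iodomethane, CI; lithium diisopropylamide, [Li+].CC(C)[N-]C(C)C (supplies the lithium of 7 only)
Why: Kinetic enolate alkylation; C3 is the only position that can be deprotonated, because C1 is fully substituted and C5 is vinylic. The methyl group should enter mainly anti to the C2 arm, but this centre is planarised again in step 5, so its configuration does not matter.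

Step 5
Reactants: 8 3-[(1S,6S)-2,2-dimethoxy-6-methyl-5-oxocyclohex-3-en-1-yl]propyl 2,2-dimethylpropanoate; 9 allyl bromide (3-bromoprop-1-ene)
Product: 11 3-[(1S,6S)-2,2-dimethoxy-6-methyl-5-oxo-6-(prop-2-en-1-yl)cyclohex-3-en-1-yl]propyl 2,2-dimethylpropanoate, via lithium enolate 10 (not isolated)
Conditions: LiN(i-Pr)2, THF, −78 → −20 °C; DMPU, 9, −78 → 0 °C
Reagents that add atoms: lithium diisopropylamide, [Li+].CC(C)[N-]C(C)C (supplies the lithium of 10 only)
Why: Second α′-alkylation at the same carbon builds the quaternary C3, for which a reactive allylic bromide is needed. The electrophile should approach anti to the adjacent C2 arm, which places allyl trans and methyl cis to that arm as the target requires.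

Step 6
Reactants: 11 3-[(1S,6S)-2,2-dimethoxy-6-methyl-5-oxo-6-(prop-2-en-1-yl)cyclohex-3-en-1-yl]propyl 2,2-dimethylpropanoate
Product: 12 3-[(1S,2S)-6,6-dimethoxy-2-methyl-3-oxo-2-(prop-2-en-1-yl)cyclohexyl]propyl 2,2-dimethylpropanoate
Conditions: Cu(OAc)2·H2O (5 mol%), 1,2-bis(diphenylphosphino)benzene (5 mol%), (HMe2Si)2O, t-BuOH, PhMe, rt
Reagents that add atoms: none
Why: Copper hydride conjugate reduction delivers hydride to the enone β-carbon only and should leave the isolated monosubstituted olefin, the ketal and the pivalate untouched; no stereocentre is formed. Hydrogenation is avoided because it would also saturate the allyl group.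

Step 7
Reactants: 12 3-[(1S,2S)-6,6-dimethoxy-2-methyl-3-oxo-2-(prop-2-en-1-yl)cyclohexyl]propyl 2,2-dimethylpropanoate
Product: 13 3-[(1S,2S,3R)-3-hydroxy-6,6-dimethoxy-2-methyl-2-(prop-2-en-1-yl)cyclohexyl]propyl 2,2-dimethylpropanoate
Conditions: (S)-1-methyl-3,3-diphenyltetrahydro-1H,3H-pyrrolo[1,2-c][1,3,2]oxazaborole (0.5 equiv), catecholborane, PhMe, −40 → −20 °C; MeOH
Reagents that add atoms: none
Why: Corey–Bakshi–Shibata reduction; the catalyst binds the carbonyl lone pair on the side of the C5 methylene, away from quaternary C3, and the (S)-catalyst should deliver hydride to the face that carries the C2 arm and the C3 methyl group, giving the (R)-carbinol with its hydroxyl cis to the allyl group. Catecholborane is the hydride source because it does not hydroborate the allyl group at this temperature.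

Step 8
Reactants: 13 3-[(1S,2S,3R)-3-hydroxy-6,6-dimethoxy-2-methyl-2-(prop-2-en-1-yl)cyclohexyl]propyl 2,2-dimethylpropanoate
Product: 14 3-[(1S,2S,3R)-3-hydroxy-2-methyl-6-oxo-2-(prop-2-en-1-yl)cyclohexyl]propyl 2,2-dimethylpropanoate
Conditions: 1 M aq. HCl, THF, 0 °C → rt
Reagents that add atoms: water, O
Why: Hydrolysis of a dimethyl ketal under mild aqueous acid, which the secondary alcohol, the pivalate and the allyl group tolerate. Conditions are kept mild because C2 is now α to a ketone and could epimerise.

Step 9
Reactants: 14 3-[(1S,2S,3R)-3-hydroxy-2-methyl-6-oxo-2-(prop-2-en-1-yl)cyclohexyl]propyl 2,2-dimethylpropanoate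
Product: 15 3-[(1S,2S,3R,6S)-3,6-dihydroxy-2,6-dimethyl-2-(prop-2-en-1-yl)cyclohexyl]propyl 2,2-dimethylpropanoate (cis-1,4-diol) and 16 its (6R) epimer (trans-1,4-diol); the two are not separated
Conditions: CeCl3, MeLi, THF, −78 °C; then 14, −78 → −40 °C
Reagents that add atoms: methyllithium, [Li]C (delivered as MeCeCl2)
Why: Organocerium addition to an enolisable, α-branched ketone; the weakly basic reagent should suppress enolisation, which protects C2, and should spare the pivalate at low temperature. Either face may be attacked, since both tertiary carbinols are wanted: step 10 erases C1.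

Step 10
Reactants: 15 cis-1,4-diol; 16 trans-1,4-diol (used as the mixture from step 9)
Product: 17 3-[(1S,2S,3S,4R)-1,3-dimethyl-3-(prop-2-en-1-yl)-7-oxabicyclo[2.2.1]heptan-2-yl]propyl 2,2-dimethylpropanoate
Conditions: TsOH·H2O (10 mol%), PhMe, 60 °C
Reagents that add atoms: none
Why: Either epimer is protonated at the tertiary C1 hydroxyl and loses water to give one and the same tertiary cyclohexyl cation, so 15 and 16 converge. The ring flexes to a boat in which the C4 hydroxyl lies over the empty orbital at C1, and O–C1 bond formation followed by loss of a proton gives the bridged ether. The closest known reaction is the acid-catalysed cyclodehydration of p-menthane-1,4-diols to the 1,4-cineole skeleton. The one new ring is closed by transannular attack of oxygen on a trigonal carbon; counted through C5–C6 it is an oxolane formed in a 5-exo-trig sense. The only new stereocentre, C1, is fixed by the bridge itself: a one-atom link between C1 and C4 must be cis, so the (4R) carbinol set in step 7 dictates (1S). The step needs ionisation at C1 only, which the tertiary versus secondary nature of the two carbinols secures, and capture by oxygen faster than proton loss, hydride shift from C2 or attack by a π bond. Alkenes formed by proton loss towards C6 or the C1 methyl group can re-enter through the same cation under the conditions, the pre-placed C4 hydroxyl makes the capture intramolecular, and the pivalate and the monosubstituted olefin are poorly nucleophilic spectators.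

Step 11
Reactants: 17 3-[(1S,2S,3S,4R)-1,3-dimethyl-3-(prop-2-en-1-yl)-7-oxabicyclo[2.2.1]heptan-2-yl]propyl 2,2-dimethylpropanoate
Product: 19 3-[(1S,2S,3S,4R)-3-(3-hydroxypropyl)-1,3-dimethyl-7-oxabicyclo[2.2.1]heptan-2-yl]propyl 2,2-dimethylpropanoate, via B-alkyl-9-borabicyclo[3.3.1]nonane 18 (not isolated)
Conditions: 9-BBN, THF, 0 °C → rt; then 3 M NaOH, 30% H2O2, 0 °C
Reagents that add atoms: 9-borabicyclo[3.3.1]nonane, B1C2CCCC1CCC2 (supplies the boron of 18 only); hydrogen peroxide, OO
Why: Anti-Markovnikov hydroboration–oxidation of the terminal olefin; the hindered pivalate should survive a short, cold alkaline oxidation.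

Step 12
Reactants: 19 3-[(1S,2S,3S,4R)-3-(3-hydroxypropyl)-1,3-dimethyl-7-oxabicyclo[2.2.1]heptan-2-yl]propyl 2,2-dimethylpropanoate
Product: 20 3-[(1S,2S,3S,4R)-1,3-dimethyl-3-(3-oxopropyl)-7-oxabicyclo[2.2.1]heptan-2-yl]propyl 2,2-dimethylpropanoate
Conditions: Dess–Martin periodinane, NaHCO3, CH2Cl2, rt
Reagents that add atoms: none
Why: Dess–Martin oxidation of a primary alcohol to the aldehyde under buffered, non-acidic conditions that leave the bridged ether alone.

Step 13
Reactants: 20 3-[(1S,2S,3S,4R)-1,3-dimethyl-3-(3-oxopropyl)-7-oxabicyclo[2.2.1]heptan-2-yl]propyl 2,2-dimethylpropanoate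
Product: 21 3-[(1S,2S,3S,4R)-1,3-dimethyl-3-(4-methylpent-3-en-1-yl)-7-oxabicyclo[2.2.1]heptan-2-yl]propyl 2,2-dimethylpropanoate
Conditions: i-PrPPh3I, n-BuLi, THF, 0 °C; then 20, −78 °C → rt
Reagents that add atoms: isopropyltriphenylphosphonium iodide, CC(C)[P+](c1ccccc1)(c1ccccc1)c1ccccc1.[I-]
Why: Wittig olefination with the isopropylidene ylide gives the trisubstituted olefin with no geometry to control; the aldehyde should react far faster than the hindered pivalate.

Step 14
Reactants: 21 3-[(1S,2S,3S,4R)-1,3-dimethyl-3-(4-methylpent-3-en-1-yl)-7-oxabicyclo[2.2.1]heptan-2-yl]propyl 2,2-dimethylpropanoate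
Product: 22 3-[(1S,2S,3S,4R)-1,3-dimethyl-3-(4-methylpent-3-en-1-yl)-7-oxabicyclo[2.2.1]heptan-2-yl]propan-1-ol
Conditions: i-Bu2AlH, CH2Cl2, −78 °C
Reagents that add atoms: none
Why: Reductive cleavage of the pivalate by an aluminium hydride; the olefin and the ether are inert.

Step 15
Reactants: 22 3-[(1S,2S,3S,4R)-1,3-dimethyl-3-(4-methylpent-3-en-1-yl)-7-oxabicyclo[2.2.1]heptan-2-yl]propan-1-ol
Product: 23 3-[(1S,2S,3S,4R)-1,3-dimethyl-3-(4-methylpent-3-en-1-yl)-7-oxabicyclo[2.2.1]heptan-2-yl]propanal
Conditions: Dess–Martin periodinane, NaHCO3, CH2Cl2, rt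
Reagents that add atoms: none
Why: Dess–Martin oxidation; the trisubstituted olefin is not touched.

Step 16
Reactants: 23 3-[(1S,2S,3S,4R)-1,3-dimethyl-3-(4-methylpent-3-en-1-yl)-7-oxabicyclo[2.2.1]heptan-2-yl]propanal
Product: 24 (1S,2S,3S,4R)-2-(but-3-yn-1-yl)-1,3-dimethyl-3-(4-methylpent-3-en-1-yl)-7-oxabicyclo[2.2.1]heptane
Conditions: dimethyl (1-diazo-2-oxopropyl)phosphonate, K2CO3, MeOH, 0 °C → rt
Reagents that add atoms: dimethyl (1-diazo-2-oxopropyl)phosphonate, CC(=O)C(=[N+]=[N-])P(=O)(OC)OC
Why: Seyferth–Gilbert homologation in its Ohira–Bestmann form turns the aldehyde into the terminal alkyne with one added carbon under mild base; the aldehyde has no stereocentre at its α-carbon.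

Step 17
Reactants: 24 (1S,2S,3S,4R)-2-(but-3-yn-1-yl)-1,3-dimethyl-3-(4-methylpent-3-en-1-yl)-7-oxabicyclo[2.2.1]heptane
Product: 26 (2E)-5-[(1S,2S,3S,4R)-1,3-dimethyl-3-(4-methylpent-3-en-1-yl)-7-oxabicyclo[2.2.1]heptan-2-yl]-3-methylpent-2-en-1-ol, via (E)-alkenyldimethylalane 25 (not isolated)
Conditions: Me3Al, Cp2ZrCl2, CH2Cl2, 0 °C → rt; then n-BuLi, THF, −78 °C; (CH2O)n, → rt
Reagents that add atoms: trimethylaluminium, C[Al](C)C; formaldehyde (from paraformaldehyde), C=O
Why: Negishi zirconium-catalysed carboalumination adds methyl and aluminium syn across the terminal alkyne with aluminium at the terminus, and the alanate is hydroxymethylated with retention. The E allylic alcohol should therefore form as a single geometric isomer, which an olefination of a methyl ketone would not guarantee.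

Step 18
Reactants: 26 (2E)-5-[(1S,2S,3S,4R)-1,3-dimethyl-3-(4-methylpent-3-en-1-yl)-7-oxabicyclo[2.2.1]heptan-2-yl]-3-methylpent-2-en-1-ol
Product: 27 [(2S,3S)-3-{2-[(1S,2S,3S,4R)-1,3-dimethyl-3-(4-methylpent-3-en-1-yl)-7-oxabicyclo[2.2.1]heptan-2-yl]ethyl}-3-methyloxiran-2-yl]methanol
Conditions: Ti(OiPr)4, L-(+)-diethyl tartrate, t-BuOOH, 4 Å molecular sieves, CH2Cl2, −20 °C
Reagents that add atoms: tert-butyl hydroperoxide, CC(C)(C)OO
Why: Sharpless asymmetric epoxidation; the L-(+)-tartrate complex should give the (2S,3S)-epoxide of an E-3-methylalk-2-en-1-ol, as with geraniol, and it epoxidises only the allylic alcohol, not the remote trisubstituted olefin.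

Step 19
Reactants: 27 [(2S,3S)-3-{2-[(1S,2S,3S,4R)-1,3-dimethyl-3-(4-methylpent-3-en-1-yl)-7-oxabicyclo[2.2.1]heptan-2-yl]ethyl}-3-methyloxiran-2-yl]methanol
Product: 28 (2S,3R)-3-(iodomethyl)-2-methyl-2-{2-[(1S,2S,3S,4R)-1,3-dimethyl-3-(4-methylpent-3-en-1-yl)-7-oxabicyclo[2.2.1]heptan-2-yl]ethyl}oxirane
Conditions: I2, PPh3, imidazole, CH2Cl2, 0 °C
Reagents that add atoms: iodine, II
Why: Appel-type iodination of the primary alcohol without touching the epoxide; no stereocentre is affected (the descriptor at the former C2 changes only through priority).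

Step 20
Reactants: 28 (2S,3R)-3-(iodomethyl)-2-methyl-2-{2-[(1S,2S,3S,4R)-1,3-dimethyl-3-(4-methylpent-3-en-1-yl)-7-oxabicyclo[2.2.1]heptan-2-yl]ethyl}oxirane
Product: 29 (3S)-5-[(1S,2S,3S,4R)-1,3-dimethyl-3-(4-methylpent-3-en-1-yl)-7-oxabicyclo[2.2.1]heptan-2-yl]-3-methylpent-1-en-3-ol
Conditions: Zn dust, AcOH, EtOH, rt
Reagents that add atoms: none
Why: Reductive elimination of the β-iodo epoxide (zinc inserts into C–I, the epoxide opens) gives the transposed tertiary allylic alcohol. The tertiary C–O bond is never broken, so the (S) configuration set in step 18 is carried over.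

Step 21
Reactants: 29 (3S)-5-[(1S,2S,3S,4R)-1,3-dimethyl-3-(4-methylpent-3-en-1-yl)-7-oxabicyclo[2.2.1]heptan-2-yl]-3-methylpent-1-en-3-ol
Product: 30 triethyl({(3S)-5-[(1S,2S,3S,4R)-1,3-dimethyl-3-(4-methylpent-3-en-1-yl)-7-oxabicyclo[2.2.1]heptan-2-yl]-3-methylpent-1-en-3-yl}oxy)silane
Conditions: Et3SiOTf, 2,6-lutidine, CH2Cl2, −78 → 0 °C
Reagents that add atoms: triethylsilyl trifluoromethanesulfonate, CC[Si](CC)(CC)OS(=O)(=O)C(F)(F)F
Why: Silylation of a hindered tertiary alcohol with a silyl triflate and a hindered base; the ether keeps the allylic carbinol from being activated and ionised in step 24.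

Step 22
Reactants: 30 triethyl({(3S)-5-[(1S,2S,3S,4R)-1,3-dimethyl-3-(4-methylpent-3-en-1-yl)-7-oxabicyclo[2.2.1]heptan-2-yl]-3-methylpent-1-en-3-yl}oxy)silane
Product: 31 the (2R)-3,3-dimethyloxiran-2-yl epoxide of 30 (triethylsilyl ether of 29 whose C3 arm is 2-[(2R)-3,3-dimethyloxiran-2-yl]ethyl)
Conditions: 1,2:4,5-di-O-isopropylidene-β-D-erythro-2,3-hexodiulo-2,6-pyranose (0.3 equiv), KHSO5 (as 2KHSO5·KHSO4·K2SO4), K2CO3, Bu4NHSO4, MeCN/CH2(OMe)2/aq. buffer (pH 10.5), 0 °C
Reagents that add atoms: potassium peroxymonosulfate, [K+].[O-]S(=O)(=O)OO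
Why: Shi epoxidation; the dioxirane of the D-fructose-derived ketone should give the (R)-epoxide of a 2-methylalk-2-ene through the spiro transition state, under catalyst control remote from the core. The electron-rich trisubstituted olefin reacts far faster than the vinyl group.

Step 23
Reactants: 31 the (2R)-epoxide
Product: 32 (3S)-bromohydrin (triethylsilyl ether of 29 whose C3 arm is (3S)-3-bromo-4-hydroxy-4-methylpentyl)
Conditions: Li2NiBr4, THF, 0 °C → rt
Reagents that add atoms: dilithium tetrabromonickelate, [Li+].[Li+].[Ni+2].[Br-].[Br-].[Br-].[Br-]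
Why: Opening of an epoxide by soft, weakly Lewis-acidic bromide in an SN2 sense at the less substituted carbon; inversion there converts the (R)-epoxide carbon into the (S)-C–Br centre and leaves a tertiary alcohol. The silyl ether and the bridged ether should not respond to this near-neutral reagent.

Step 24
Reactants: 32 (3S)-bromohydrin
Product: 33 triethylsilyl ether of the target (C3 arm = (3S)-3-bromo-4-chloro-4-methylpentyl)
Conditions: 1-chloro-N,N,2-trimethylprop-1-en-1-amine, CH2Cl2, 0 °C → rt
Reagents that add atoms: 1-chloro-N,N,2-trimethylprop-1-en-1-amine, CC(C)=C(Cl)N(C)C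
Why: Dehydroxychlorination of a tertiary alcohol by an α-chloroenamine under neutral conditions: the alkoxyiminium chloride ionises with help from the neighbouring bromine, and chloride opens the bromonium ion at the tertiary carbon. Bromine never leaves its carbon, so the (S) centre is retained, and the silyl ether has no free hydroxyl for the reagent to activate.

Step 25
Reactants: 33 triethylsilyl ether of the target
Product: 34 (3S)-5-[(1S,2S,3S,4R)-3-[(3S)-3-bromo-4-chloro-4-methylpentyl]-1,3-dimethyl-7-oxabicyclo[2.2.1]heptan-2-yl]-3-methylpent-1-en-3-ol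
Conditions: HF·pyridine, pyridine, THF, 0 °C → rt
Reagents that add atoms: none
Why: Fluoride cleavage of the silyl ether under buffered conditions that are neither basic enough to eliminate HCl or HBr nor acidic enough to ionise the tertiary allylic alcohol.

## Compound list

1 | 3-bromopropan-1-ol | OCCCBr | starting material
2 | 3-bromopropyl 2,2-dimethylpropanoate | CC(C)(C)C(=O)OCCCBr | intermediate
3 | 3-iodopropyl 2,2-dimethylpropanoate | CC(C)(C)C(=O)OCCCI | intermediate
4 | 4,4-dimethoxycyclohexa-2,5-dien-1-one | COC1(OC)C=CC(=O)C=C1 | starting material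
5 | bis[3-(pivaloyloxy)propyl]zinc | CC(C)(C)C(=O)OCCC[Zn]CCCOC(=O)C(C)(C)C | intermediate (not isolated)
6 | 3-[(1S)-2,2-dimethoxy-5-oxocyclohex-3-en-1-yl]propyl 2,2-dimethylpropanoate | CC(C)(C)C(=O)OCCC[C@H]1CC(=O)C=CC1(OC)OC | intermediate
7 | lithium dienolate of 6 (enolate at C3–C4) | [Li+].CC(C)(C)C(=O)OCCC[C@H]1C=C([O-])C=CC1(OC)OC | intermediate (not isolated)
8 | 3-[(1S,6S)-2,2-dimethoxy-6-methyl-5-oxocyclohex-3-en-1-yl]propyl 2,2-dimethylpropanoate (methyl trans to the arm; its C6 epimer serves equally) | CC(C)(C)C(=O)OCCC[C@H]1[C@H](C)C(=O)C=CC1(OC)OC | intermediate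
9 | allyl bromide (3-bromoprop-1-ene) | C=CCBr | starting material
10 | lithium enolate of 8 | [Li+].CC(C)(C)C(=O)OCCC[C@H]1C(C)=C([O-])C=CC1(OC)OC | intermediate (not isolated)
11 | 3-[(1S,6S)-2,2-dimethoxy-6-methyl-5-oxo-6-(prop-2-en-1-yl)cyclohex-3-en-1-yl]propyl 2,2-dimethylpropanoate | CC(C)(C)C(=O)OCCC[C@H]1[C@](C)(CC=C)C(=O)C=CC1(OC)OC | intermediate
12 | 3-[(1S,2S)-6,6-dimethoxy-2-methyl-3-oxo-2-(prop-2-en-1-yl)cyclohexyl]propyl 2,2-dimethylpropanoate | CC(C)(C)C(=O)OCCC[C@H]1[C@](C)(CC=C)C(=O)CCC1(OC)OC | intermediate
13 | 3-[(1S,2S,3R)-3-hydroxy-6,6-dimethoxy-2-methyl-2-(prop-2-en-1-yl)cyclohexyl]propyl 2,2-dimethylpropanoate | CC(C)(C)C(=O)OCCC[C@H]1[C@](C)(CC=C)[C@H](O)CCC1(OC)OC | intermediate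
14 | 3-[(1S,2S,3R)-3-hydroxy-2-methyl-6-oxo-2-(prop-2-en-1-yl)cyclohexyl]propyl 2,2-dimethylpropanoate | CC(C)(C)C(=O)OCCC[C@H]1[C@](C)(CC=C)[C@H](O)CCC1=O | intermediate
15 | 3-[(1S,2S,3R,6S)-3,6-dihydroxy-2,6-dimethyl-2-(prop-2-en-1-yl)cyclohexyl]propyl 2,2-dimethylpropanoate (cis-1,4-diol) | CC(C)(C)C(=O)OCCC[C@H]1[C@](C)(CC=C)[C@H](O)CC[C@]1(C)O | intermediate
16 | 3-[(1S,2S,3R,6R)-3,6-dihydroxy-2,6-dimethyl-2-(prop-2-en-1-yl)cyclohexyl]propyl 2,2-dimethylpropanoate (trans-1,4-diol) | CC(C)(C)C(=O)OCCC[C@H]1[C@](C)(CC=C)[C@H](O)CC[C@@]1(C)O | intermediate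
17 | 3-[(1S,2S,3S,4R)-1,3-dimethyl-3-(prop-2-en-1-yl)-7-oxabicyclo[2.2.1]heptan-2-yl]propyl 2,2-dimethylpropanoate | CC(C)(C)C(=O)OCCC[C@H]1[C@](C)(CC=C)[C@H]2CC[C@]1(C)O2 | intermediate
18 | B-alkyl-9-borabicyclo[3.3.1]nonane from 17 | CC(C)(C)C(=O)OCCC[C@H]1[C@](C)(CCCB3C4CCCC3CCC4)[C@H]2CC[C@]1(C)O2 | intermediate (not isolated)
19 | 3-[(1S,2S,3S,4R)-3-(3-hydroxypropyl)-1,3-dimethyl-7-oxabicyclo[2.2.1]heptan-2-yl]propyl 2,2-dimethylpropanoate | CC(C)(C)C(=O)OCCC[C@H]1[C@](C)(CCCO)[C@H]2CC[C@]1(C)O2 | intermediate
20 | 3-[(1S,2S,3S,4R)-1,3-dimethyl-3-(3-oxopropyl)-7-oxabicyclo[2.2.1]heptan-2-yl]propyl 2,2-dimethylpropanoate | CC(C)(C)C(=O)OCCC[C@H]1[C@](C)(CCC=O)[C@H]2CC[C@]1(C)O2 | intermediate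
21 | 3-[(1S,2S,3S,4R)-1,3-dimethyl-3-(4-methylpent-3-en-1-yl)-7-oxabicyclo[2.2.1]heptan-2-yl]propyl 2,2-dimethylpropanoate | CC(C)(C)C(=O)OCCC[C@H]1[C@](C)(CCC=C(C)C)[C@H]2CC[C@]1(C)O2 | intermediate
22 | 3-[(1S,2S,3S,4R)-1,3-dimethyl-3-(4-methylpent-3-en-1-yl)-7-oxabicyclo[2.2.1]heptan-2-yl]propan-1-ol | OCCC[C@H]1[C@](C)(CCC=C(C)C)[C@H]2CC[C@]1(C)O2 | intermediate
23 | 3-[(1S,2S,3S,4R)-1,3-dimethyl-3-(4-methylpent-3-en-1-yl)-7-oxabicyclo[2.2.1]heptan-2-yl]propanal | O=CCC[C@H]1[C@](C)(CCC=C(C)C)[C@H]2CC[C@]1(C)O2 | intermediate
24 | (1S,2S,3S,4R)-2-(but-3-yn-1-yl)-1,3-dimethyl-3-(4-methylpent-3-en-1-yl)-7-oxabicyclo[2.2.1]heptane | C#CCC[C@H]1[C@](C)(CCC=C(C)C)[C@H]2CC[C@]1(C)O2 | intermediate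
25 | (E)-alkenyldimethylalane from 24 | C[Al](C)/C=C(\C)CC[C@H]1[C@](C)(CCC=C(C)C)[C@H]2CC[C@]1(C)O2 | intermediate (not isolated)
26 | (2E)-5-[(1S,2S,3S,4R)-1,3-dimethyl-3-(4-methylpent-3-en-1-yl)-7-oxabicyclo[2.2.1]heptan-2-yl]-3-methylpent-2-en-1-ol | OC/C=C(\C)CC[C@H]1[C@](C)(CCC=C(C)C)[C@H]2CC[C@]1(C)O2 | intermediate
27 | [(2S,3S)-3-{2-[(1S,2S,3S,4R)-1,3-dimethyl-3-(4-methylpent-3-en-1-yl)-7-oxabicyclo[2.2.1]heptan-2-yl]ethyl}-3-methyloxiran-2-yl]methanol | OC[C@@H]1O[C@@]1(C)CC[C@H]2[C@](C)(CCC=C(C)C)[C@H]3CC[C@]2(C)O3 | intermediate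
28 | (2S,3R)-3-(iodomethyl)-2-methyl-2-{2-[(1S,2S,3S,4R)-1,3-dimethyl-3-(4-methylpent-3-en-1-yl)-7-oxabicyclo[2.2.1]heptan-2-yl]ethyl}oxirane | IC[C@@H]1O[C@@]1(C)CC[C@H]2[C@](C)(CCC=C(C)C)[C@H]3CC[C@]2(C)O3 | intermediate
29 | (3S)-5-[(1S,2S,3S,4R)-1,3-dimethyl-3-(4-methylpent-3-en-1-yl)-7-oxabicyclo[2.2.1]heptan-2-yl]-3-methylpent-1-en-3-ol | C=C[C@@](C)(O)CC[C@H]1[C@](C)(CCC=C(C)C)[C@H]2CC[C@]1(C)O2 | intermediate
30 | triethylsilyl ether of 29 | C=C[C@@](C)(O[Si](CC)(CC)CC)CC[C@H]1[C@](C)(CCC=C(C)C)[C@H]2CC[C@]1(C)O2 | intermediate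
31 | (2R)-3,3-dimethyloxiran-2-yl epoxide of 30 | C=C[C@@](C)(O[Si](CC)(CC)CC)CC[C@H]1[C@](C)(CC[C@H]3OC3(C)C)[C@H]2CC[C@]1(C)O2 | intermediate
32 | (3S)-3-bromo-4-hydroxy-4-methylpentyl bromohydrin (silyl ether) | C=C[C@@](C)(O[Si](CC)(CC)CC)CC[C@H]1[C@](C)(CC[C@H](Br)C(C)(C)O)[C@H]2CC[C@]1(C)O2 | intermediate
33 | triethylsilyl ether of 34 | C=C[C@@](C)(O[Si](CC)(CC)CC)CC[C@H]1[C@](C)(CC[C@H](Br)C(C)(C)Cl)[C@H]2CC[C@]1(C)O2 | intermediate
34 | (3S)-5-[(1S,2S,3S,4R)-3-[(3S)-3-bromo-4-chloro-4-methylpentyl]-1,3-dimethyl-7-oxabicyclo[2.2.1]heptan-2-yl]-3-methylpent-1-en-3-ol | C=C[C@@](C)(O)CC[C@H]1[C@](C)(CC[C@H](Br)C(C)(C)Cl)[C@H]2CC[C@]1(C)O2 | target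

## Step count and least certain steps

Total step count: 25. Longest linear sequence: 25 steps (1 to 34; 23 steps counted from dienone 4).

**Step 10 (key step).** Loss of a proton from the C1 cation may outrun ring closure if the boat needed for transannular capture is disfavoured by the eclipsing that develops between the C2 and C3 substituents. Proton loss towards C2 followed by reprotonation would scramble the C2 configuration, and hydride shift from C2 or participation of the allyl π bond may also divert the cation. Fallback, setting out from 13 and coming back at 19: the allyl group is hydroborated first (9-BBN, then NaOH/H2O2) to give the diol ketal F1; mild aqueous acid unmasks the ketone to give the dihydroxy ketone F2; non-basic Takai–Lombardo methylenation (Zn, CH2Br2, TiCl4) gives the C1-methylidene diol F3; and alkoxymercuration–demercuration (Hg(OCOCF3)2, THF, then NaBH4/NaOH) forms the same C1–O7 bond through a mercurinium ion instead of a free cation, giving 19. The allyl olefin is removed beforehand because it would compete for divalent mercury.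

**Step 23.** Bromide may attack the tertiary epoxide carbon in an SN1-like opening, or the metal salts may promote rearrangement of the epoxide to a ketone, in place of SN2 opening at the secondary carbon. Fallback, from 30 to 32: bromohydrin formation with N-bromosuccinimide in aqueous THF puts bromine on the secondary and hydroxyl on the tertiary carbon by Markovnikov opening of the bromonium ion, without facial control; 32 is then separated by preparative HPLC from its C–Br epimer, the (3R)-bromohydrin F4.

**Step 24.** The ionised intermediate may lose a proton to give an allylic bromide, or the silyl ether may be lost and the allylic carbinol ionised, instead of chloride being captured. Fallback, from 30 to 33: direct Markovnikov bromochlorination of the trisubstituted olefin with N-bromosuccinimide and Et4NCl in CH2Cl2, chloride opening the bromonium ion at the tertiary carbon; 33 is separated by preparative HPLC from the (3R)-bromochloride F5.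

**Step 7.** The catalyst's preference may be mismatched with the intrinsic facial bias of this hindered, conformationally mobile ketone, which would erode selectivity or slow the reduction. Fallback, from 12 to 13: unselective reduction with NaBH4 in MeOH, chromatographic separation of 13 from its C4 epimer F6, and return of F6 to 12 by Dess–Martin oxidation for another pass.

**Step 5.** Facial selectivity in forming the quaternary centre may be poor or reversed, because the pseudo-axial methoxy group at C1 shields the face that the C2 arm leaves open; enolisation of the hindered α-methyl ketone may also be incomplete. Fallback, from 6 to 11: the order of the alkylations is reversed, allyl bromide first to give the C3-allyl enone F7, then LiN(i-Pr)2 and MeI, so that the face preferred by the second electrophile delivers the methyl group instead.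

**Step 9.** Enolisation of the ketone may compete with addition, with epimerisation at C2 or incomplete conversion. Fallback, from 14 to 17: Takai–Lombardo methylenation (Zn, CH2Br2, TiCl4) gives the methylidene alcohol F8, and the sulfonic acid of step 10 protonates its 1,1-disubstituted olefin to the same C1 cation, which the C4 hydroxyl captures to give 17.

## Further compounds

F1 | step 10 | 3-[(1S,2S,3R)-3-hydroxy-2-(3-hydroxypropyl)-6,6-dimethoxy-2-methylcyclohexyl]propyl 2,2-dimethylpropanoate | CC(C)(C)C(=O)OCCC[C@H]1[C@](C)(CCCO)[C@H](O)CCC1(OC)OC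
F2 | step 10 | 3-[(1S,2S,3R)-3-hydroxy-2-(3-hydroxypropyl)-2-methyl-6-oxocyclohexyl]propyl 2,2-dimethylpropanoate | CC(C)(C)C(=O)OCCC[C@H]1[C@](C)(CCCO)[C@H](O)CCC1=O
F3 | step 10 | 3-[(1R,2S,3R)-3-hydroxy-2-(3-hydroxypropyl)-2-methyl-6-methylidenecyclohexyl]propyl 2,2-dimethylpropanoate | CC(C)(C)C(=O)OCCC[C@H]1[C@](C)(CCCO)[C@H](O)CCC1=C
F4 | step 23 | (3R)-bromohydrin, C–Br epimer of 32 | C=C[C@@](C)(O[Si](CC)(CC)CC)CC[C@H]1[C@](C)(CC[C@@H](Br)C(C)(C)O)[C@H]2CC[C@]1(C)O2
F5 | step 24 | (3R)-bromochloride, C–Br epimer of 33 | C=C[C@@](C)(O[Si](CC)(CC)CC)CC[C@H]1[C@](C)(CC[C@@H](Br)C(C)(C)Cl)[C@H]2CC[C@]1(C)O2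
F6 | step 7 | 3-[(1S,2S,3S)-3-hydroxy-6,6-dimethoxy-2-methyl-2-(prop-2-en-1-yl)cyclohexyl]propyl 2,2-dimethylpropanoate (C4 epimer of 13) | CC(C)(C)C(=O)OCCC[C@H]1[C@](C)(CC=C)[C@@H](O)CCC1(OC)OC
F7 | step 5 | 3-[(1S,6S)-2,2-dimethoxy-5-oxo-6-(prop-2-en-1-yl)cyclohex-3-en-1-yl]propyl 2,2-dimethylpropanoate | CC(C)(C)C(=O)OCCC[C@H]1[C@H](CC=C)C(=O)C=CC1(OC)OC
F8 | step 9 | 3-[(1R,2S,3R)-3-hydroxy-2-methyl-6-methylidene-2-(prop-2-en-1-yl)cyclohexyl]propyl 2,2-dimethylpropanoate | CC(C)(C)C(=O)OCCC[C@H]1[C@](C)(CC=C)[C@H](O)CCC1=C
A1 | alternative 1 | 6-(but-3-en-1-yl)-7-methyl-7-(4-methylpent-3-en-1-yl)-1,4-dioxaspiro[4.5]decan-8-one (arms trans) | C=CCC[C@H]1[C@](C)(CCC=C(C)C)C(=O)CCC12OCCO2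
A2 | alternative 1 | 7-methyl-1,4-dioxaspiro[4.5]dec-6-en-8-one | CC1=CC2(CCC1=O)OCCO2
A3 | alternative 1 | but-3-en-1-ylmagnesium bromide | C=CCC[Mg]Br
A4 | alternative 1 | 5-iodo-2-methylpent-2-ene | CC(C)=CCCI
A5 | alternative 2 | methyl 1,3-dimethyl-3-(4-methylpent-3-en-1-yl)-7-oxabicyclo[2.2.1]heptane-2-carboxylate (endo ester) | COC(=O)[C@H]1[C@](C)(CCC=C(C)C)[C@H]2CC[C@]1(C)O2
A6 | alternative 2 | 2-diazo-1,4-dimethyl-4-(4-methylpent-3-en-1-yl)-8-oxabicyclo[3.2.1]octan-3-one | [N-]=[N+]=C1C(=O)[C@](C)(CCC=C(C)C)[C@H]2CC[C@]1(C)O2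
A7 | alternative 3 | 2-ethenylidene-1,3-dimethyl-3-(4-methylpent-3-en-1-yl)-7-oxabicyclo[2.2.1]heptane | C=C=C1[C@](C)(CCC=C(C)C)[C@H]2CC[C@]1(C)O2
A8 | alternative 3 | 5-hydroxy-6,10-dimethyl-6-[3-(trimethylsilyl)prop-1-yn-1-yl]undec-9-en-2-one | C[Si](C)(C)CC#C[C@](C)(CCC=C(C)C)[C@H](O)CCC(C)=O
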